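**Retrosynthetic overview**
1. The symmetrical dibenzyl ether is cut at both aryl–CH2 bonds at once: two electrophilic aryl iodides plus one ⁻CH2–O–CH2⁻ linchpin (a double α-oxy carbanion equivalent), bis[(tributylstannyl)methyl] ether, joined by a twofold Stille coupling that leaves the ring bromines untouched.
2. The aryl iodide, 3,4-dibromo-5-iodocatechol, comes from O-demethylation of 2,3-dibromo-4-iodo-6-methoxyphenol.
3. That phenol comes from two OH-directed halogenations of commercial 5-bromoguaiacol: iodine para to OH, then bromine ortho to OH.
4. The linchpin comes from a Williamson union of Bu3SnCH2OH and Bu3SnCH2I.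
5. No ring is formed (both benzene rings are bought) and there is no stereocentre to set.

Assumption: the target SMILES contains no stereocentre (the molecule is achiral), so it is made as drawn and no stereocontrol is required.

**Step 1**
Reactants: 1 5-bromo-2-methoxyphenol (5-bromoguaiacol)
Product: 2 5-bromo-4-iodo-2-methoxyphenol
Conditions: NIS (1.05 equiv), TsOH·H2O (10 mol %), MeCN, 0 °C → rt, dark
Reagents that add atoms: N-iodosuccinimide, O=C1CCC(=O)N1I
Why: Electrophilic aromatic iodination (SEAr); the free OH is the dominant director and acid-activated NIS iodinates phenols at the open para position (C4), while C3 is only meta to OH and ortho to OMe.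

**Step 2**
Reactants: 2 5-bromo-4-iodo-2-methoxyphenol
Product: 3 2,3-dibromo-4-iodo-6-methoxyphenol
Conditions: NBS (1.05 equiv), i-Pr2NH (10 mol %), CH2Cl2, 0 °C
Reagents that add atoms: N-bromosuccinimide, O=C1CCC(=O)N1Br
Why: Amine-mediated ortho-selective phenol bromination (SEAr with an N-bromoamine delivered through hydrogen bonding to OH); the only free ortho position is C6 next to the existing Br, and the mild, ortho-delivered bromine source at 0 °C avoids ipso attack at the iodinated para carbon.

**Step 3**
Reactants: 3 2,3-dibromo-4-iodo-6-methoxyphenol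
Product: 5 3,4-dibromo-5-iodobenzene-1,2-diol, via cyclic bromoborane ester 4 (not isolated)
Conditions: BBr3 (2.5 equiv), CH2Cl2, −78 °C → rt; then ice-water; handle under Ar
Reagents that add atoms: boron tribromide, BrB(Br)Br (B and Br are carried by 4 only; none remain in 5)
Why: Lewis-acid aryl methyl ether cleavage (O–B complexation, bromide SN2 at the methyl group); aryl C–Br and C–I bonds are inert and the borate is hydrolysed on quench.

**Step 4**
Reactants: 6 (tributylstannyl)methanol; 7 tributyl(iodomethyl)stannane
Product: 9 bis[(tributylstannyl)methyl] ether, via sodium alkoxide 8 (not isolated)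
Conditions: NaH (1.2 equiv), THF/DMF 4:1, 0 °C, 30 min; then 7 (1.05 equiv), 0 °C → rt
Reagents that add atoms: sodium hydride, [Na+].[H-] (Na is carried by 8 only; none remains in 9)
Why: Williamson ether synthesis; the unhindered primary iodide α to tin is a good SN2 electrophile for alkoxides, and stannylmethyl alkoxides are routinely O-alkylated without loss of tin.

**Step 5 (key step)**
Reactants: 5 3,4-dibromo-5-iodobenzene-1,2-diol (2.3 equiv); 9 bis[(tributylstannyl)methyl] ether (1.0 equiv)
Product: 13 bis(2,3-dibromo-4,5-dihydroxybenzyl) ether, via bis-TMS ether 10 (not isolated), via mono-coupled stannane 11 (not isolated), via tetra-TMS ether 12 (not isolated)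
Conditions: (i) HMDS (1.15 equiv per 5), (NH4)2SO4 (cat.), toluene, 80 °C, then evaporate; (ii) Pd2(dba)3 (5 mol %), P(2-furyl)3 (20 mol %), CuI (20 mol %), dioxane, 75 °C, 9 added over 2 h, Ar; (iii) aq NaH2PO4 (pH ≈ 5)/THF, 0 °C → rt; MeCN/hexane partition to remove tin
Reagents that add atoms: hexamethyldisilazane, C[Si](C)(C)N[Si](C)(C)C (Me3Si groups are carried by 10–12 only; none remain in 13)
Why: Proposed new method: a twofold Migita–Kosugi–Stille coupling in which each Sn–CH2–O carbon of 9 acts as an α-alkoxy carbanion (a donor at a carbon that is normally an acceptor) toward the electrophilic C–I carbon. Pd(0) inserts into C–I far faster than into the hindered C–Br bonds, and the α-oxygen makes CH2OR transfer from tin in preference to butyl. Keeping 10 in excess while 9 is added slowly stops Pd from inserting into the ortho C–Br of 11, which would close a phthalan ring. The transient TMS ethers keep the catechol away from Pd and Cu and hydrolyse on the buffered work-up. The closest known reaction is the Pd-catalysed hydroxymethylation or alkoxymethylation of aryl halides with Bu3SnCH2OH or Bu3SnCH2OR.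

**Compound list**
1 | 5-bromo-2-methoxyphenol | COc1ccc(Br)cc1O | starting material
2 | 5-bromo-4-iodo-2-methoxyphenol | COc1cc(I)c(Br)cc1O | intermediate
3 | 2,3-dibromo-4-iodo-6-methoxyphenol | COc1cc(I)c(Br)c(Br)c1O | intermediate
4 | 2,4,5-tribromo-6-iodo-1,3,2-benzodioxaborole (not isolated) | BrB1Oc2cc(I)c(Br)c(Br)c2O1 | intermediate
5 | 3,4-dibromo-5-iodobenzene-1,2-diol | Oc1cc(I)c(Br)c(Br)c1O | intermediate
6 | (tributylstannyl)methanol | CCCC[Sn](CCCC)(CCCC)CO | starting material
7 | tributyl(iodomethyl)stannane | CCCC[Sn](CCCC)(CCCC)CI | starting material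
8 | sodium (tributylstannyl)methanolate (not isolated) | CCCC[Sn](CCCC)(CCCC)C[O-].[Na+] | intermediate
9 | bis[(tributylstannyl)methyl] ether | CCCC[Sn](CCCC)(CCCC)COC[Sn](CCCC)(CCCC)CCCC | intermediate
10 | 3,4-dibromo-5-iodo-1,2-bis(trimethylsilyloxy)benzene (not isolated) | C[Si](C)(C)Oc1cc(I)c(Br)c(Br)c1O[Si](C)(C)C | intermediate
11 | tributyl({[2,3-dibromo-4,5-bis(trimethylsilyloxy)benzyl]oxy}methyl)stannane (not isolated) | CCCC[Sn](CCCC)(CCCC)COCc1cc(O[Si](C)(C)C)c(O[Si](C)(C)C)c(Br)c1Br | intermediate
12 | bis[2,3-dibromo-4,5-bis(trimethylsilyloxy)benzyl] ether (not isolated) | C[Si](C)(C)Oc1cc(COCc2cc(O[Si](C)(C)C)c(O[Si](C)(C)C)c(Br)c2Br)c(Br)c(Br)c1O[Si](C)(C)C | intermediate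
13 | bis(2,3-dibromo-4,5-dihydroxybenzyl) ether | Oc1cc(COCc2cc(O)c(O)c(Br)c2Br)c(Br)c(Br)c1O | target

**Totals**
Total step count: 5 (steps 1, 2, 3 and 5 on the arene; step 4 makes the linchpin).
Longest linear sequence: 4 steps (1 → 2 → 3 → 5 → 13).

**Three steps most likely to fail, with fallbacks**

Step 5 (twofold Stille; risks are slow sp3 transmetalation next to an ortho bromine, phthalan formation from 11, and partial reaction at C–Br). The fallback sets out from 10, made in the flask from 5 exactly as in step 5, and makes one C–C bond per arene with the simple hydroxymethyl-anion reagent 6. Coupling 10 with 6 (1.2 equiv) under Pd(PPh3)4 in dioxane at 80 °C gives [2,3-dibromo-4,5-bis(trimethylsilyloxy)phenyl]methanol F1. The same buffered work-up releases 3,4-dibromo-5-(hydroxymethyl)benzene-1,2-diol F2. The ether is then closed by C–O bond formation: acid-catalysed dehydrative self-condensation of F2 (TsOH cat., dry dioxane, 4 Å sieves, 40 °C, through the p-quinone methide or benzylic cation) comes back to the route at 13.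

Step 2 (ortho bromination of a p-iodophenol; risk is ipso bromodeiodination and halogen scrambling). The fallback sets out from 1 and reverses the halogenation order so that no iodine is present when bromine is introduced. Ortho-selective bromination of 1 with t-BuNH2/Br2 in toluene at −78 °C gives 2,3-dibromo-6-methoxyphenol F3. Para iodination of F3 with NIS/TsOH in MeCN, where only the position para to OH remains activated, comes back to the route at 3.

Step 4 (Williamson on a stannylmethyl alkoxide; risk is low conversion or loss of tin under basic conditions). The fallback sets out from 6 and forms the second C–Sn bond last instead of the C–O bond. Treating 6 with paraformaldehyde and TMSCl in CH2Cl2 at 0 °C gives tributyl[(chloromethoxy)methyl]stannane F4. Tributylstannyllithium F5, generated from Bu3SnH and LDA in THF at −78 °C, then displaces the chloride of F4 and comes back to the route at 9.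

**Further compounds**
F1 | step 5 | [2,3-dibromo-4,5-bis(trimethylsilyloxy)phenyl]methanol | C[Si](C)(C)Oc1cc(CO)c(Br)c(Br)c1O[Si](C)(C)C
F2 | step 5 | 3,4-dibromo-5-(hydroxymethyl)benzene-1,2-diol | OCc1cc(O)c(O)c(Br)c1Br
F3 | step 2 | 2,3-dibromo-6-methoxyphenol | COc1ccc(Br)c(Br)c1O
F4 | step 4 | tributyl[(chloromethoxy)methyl]stannane | CCCC[Sn](CCCC)(CCCC)COCCl
F5 | step 4 | tributylstannyllithium | [Li][Sn](CCCC)(CCCC)CCCC
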